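**Retrosynthetic overview**

1. The C7''–C8'' bond is cut. C8'' carries the aryl ether oxygen to the 2,6-dimethoxyphenyl ring and lies between the benzylic carbinol C7'' and the one-carbon terminus C9''. With C9'' raised to an imide carbonyl, this O–CH unit is an enolisable glycolate, so the bond is made by an auxiliary-controlled syn glycolate aldol onto O-benzylvanillin that joins both halves and sets C7'' and C8'' together.
2. After the aldol, C9'' is taken back down (imide → CH2OH → CH2OTs → CH3) and the two benzyl ethers are removed last.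
3. The aryloxyacetyl imide comes from an sp3–sp2 Negishi coupling (C7'–aryl bond) of a 4-aryl-2,3-dimethylbutylzinc with the (4-bromo-2,6-dimethoxyphenoxy)acetyl imide.
4. C8 and C8' come from one catalytic desymmetrising arylation of meso-2,3-dimethylsuccinic anhydride (C7–aryl bond); C7 and C7' are then reduced from carbonyl to CH2.
5. No ring of the target is formed in the route: the three benzene rings are bought, and the anhydride and oxazolidinone rings are temporary.

Key step: step 9

Assumption: one enantiomer of the phosphinooxazoline ligand is taken to direct the arylzinc to the anhydride carbonyl that leads to the (2S,3R) keto acid; a calibration run settles which.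

**Route**

Step 1
Reactants: 1 meso-2,3-dimethylsuccinic acid
Product: 2 cis-2,3-dimethylsuccinic anhydride
Conditions: AcCl (neat), reflux; evaporation
Reagents that add atoms: none
Why: Cyclodehydration of a 1,4-diacid to the five-membered anhydride under non-basic conditions touches neither stereocentre, so the meso acid should give only the cis (meso) anhydride.

Step 2
Reactants: 2 cis-2,3-dimethylsuccinic anhydride; 3 1-(benzyloxy)-4-bromo-2-methoxybenzene
Product: 6 (2S,3R)-4-[4-(benzyloxy)-3-methoxyphenyl]-2,3-dimethyl-4-oxobutanoic acid, via aryllithium 4 (not isolated), via arylzinc triflate 5 (not isolated)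
Conditions: 3, n-BuLi, THF, −78 °C; Zn(OTf)2, −78 °C → rt; then 2, [Rh(cod)Cl]2 (cat.), t-Bu-PHOX (cat., whichever enantiomer delivers the (2S,3R) keto acid), THF, 50 °C; aq. HCl (the acid is enriched by crystallisation of an amine salt if needed)
Reagents that add atoms: none
Why: Rhodium-catalysed enantioselective desymmetrisation of a meso cyclic anhydride by arylzinc acylation (oxidative addition into one enantiotopic C(=O)–O bond selected by the chiral P,N ligand, transmetalation, reductive elimination) reveals both methyl-bearing centres C8 and C8' in one catalytic event, and the ketone/zinc carboxylate product is not enolised under the neutral conditions.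

Step 3
Reactants: 6 (2S,3R)-4-[4-(benzyloxy)-3-methoxyphenyl]-2,3-dimethyl-4-oxobutanoic acid
Product: 7 (2S,3S)-4-[4-(benzyloxy)-3-methoxyphenyl]-2,3-dimethylbutanoic acid
Conditions: Et3SiH (excess), TFA, CH2Cl2, 0 °C → rt
Reagents that add atoms: none
Why: Ionic hydrogenation of an electron-rich aryl ketone, in which the 4-alkoxyphenyl group stabilises the benzylic cation that takes up hydride twice, no second arene is present to trap it, and C8 should keep its configuration as long as hydride capture (excess silane, low temperature) outruns proton loss from the cation.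

Step 4
Reactants: 7 (2S,3S)-4-[4-(benzyloxy)-3-methoxyphenyl]-2,3-dimethylbutanoic acid
Product: 8 (2S,3S)-4-[4-(benzyloxy)-3-methoxyphenyl]-2,3-dimethylbutan-1-ol
Conditions: BH3·SMe2, THF, 0 °C → rt; MeOH
Reagents that add atoms: none
Why: Chemoselective borane reduction of a carboxylic acid to the primary alcohol without acid or base, so C8 and C8' are untouched.

Step 5
Reactants: 8 (2S,3S)-4-[4-(benzyloxy)-3-methoxyphenyl]-2,3-dimethylbutan-1-ol
Product: 9 1-(benzyloxy)-4-[(2S,3S)-4-iodo-2,3-dimethylbutyl]-2-methoxybenzene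
Conditions: I2, PPh3, imidazole, CH2Cl2, 0 °C → rt
Reagents that add atoms: iodine, II
Why: Appel-type iodination of a primary alcohol by SN2 at the CH2 group, which does not involve the stereocentres.

Step 6
Reactants: 10 (R)-4-benzyloxazolidin-2-one; 11 bromoacetyl bromide
Product: 13 (R)-4-benzyl-3-(2-bromoacetyl)oxazolidin-2-one, via lithium oxazolidinide 12 (not isolated)
Conditions: n-BuLi, THF, −78 °C; then 11, −78 → 0 °C
Reagents that add atoms: none
Why: N-Acylation of the lithiated oxazolidinone, in which the acyl bromide reacts far faster than the alkyl bromide at −78 °C and the auxiliary stereocentre is not affected.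

Step 7
Reactants: 13 (R)-4-benzyl-3-(2-bromoacetyl)oxazolidin-2-one; 14 4-bromo-2,6-dimethoxyphenol
Product: 15 (R)-4-benzyl-3-[2-(4-bromo-2,6-dimethoxyphenoxy)acetyl]oxazolidin-2-one
Conditions: K2CO3, acetone, rt
Reagents that add atoms: none
Why: Williamson ether synthesis in which the phenoxide displaces the activated α-bromide of the imide by SN2 under mild carbonate conditions that should leave the imide carbonyls and the aryl bromide alone.

Step 8
Reactants: 9 1-(benzyloxy)-4-[(2S,3S)-4-iodo-2,3-dimethylbutyl]-2-methoxybenzene; 15 (R)-4-benzyl-3-[2-(4-bromo-2,6-dimethoxyphenoxy)acetyl]oxazolidin-2-one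
Product: 17 (R)-4-benzyl-3-(2-{4-[(2R,3S)-4-(4-(benzyloxy)-3-methoxyphenyl)-2,3-dimethylbutyl]-2,6-dimethoxyphenoxy}acetyl)oxazolidin-2-one, via alkylzinc iodide 16 (not isolated)
Conditions: Zn dust, LiCl, THF, 40 °C; then 15, Pd(OAc)2 (cat.), SPhos (cat.), THF, rt → 40 °C
Reagents that add atoms: none
Why: LiCl-promoted zinc insertion into the primary iodide followed by sp3–sp2 Negishi cross-coupling, in which the alkylzinc tolerates imide and benzyl ether, the β-stereocentre cannot epimerise, and the bulky biarylphosphine suppresses β-hydride elimination.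

Step 9
Reactants: 17 (R)-4-benzyl-3-(2-{4-[(2R,3S)-4-(4-(benzyloxy)-3-methoxyphenyl)-2,3-dimethylbutyl]-2,6-dimethoxyphenoxy}acetyl)oxazolidin-2-one; 18 4-(benzyloxy)-3-methoxybenzaldehyde
Product: 21 (R)-4-benzyl-3-[(2R,3S)-3-[4-(benzyloxy)-3-methoxyphenyl]-2-{4-[(2R,3S)-4-(4-(benzyloxy)-3-methoxyphenyl)-2,3-dimethylbutyl]-2,6-dimethoxyphenoxy}-3-hydroxypropanoyl]oxazolidin-2-one, via boron enolate 19 (not isolated), via boron aldolate 20 (not isolated)
Conditions: Bu2BOTf, i-Pr2NEt, CH2Cl2, 0 °C; then 18, −78 → 0 °C; pH 7 buffer, MeOH, 30% H2O2, 0 °C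
Reagents that add atoms: none
Why: Soft enolisation of the N-aryloxyacetyl imide with Bu2BOTf/i-Pr2NEt should give only the (Z)-boron enolate, which adds to the aldehyde through a closed chair-like Zimmerman–Traxler transition state; the closest known reaction type is the Evans syn glycolate aldol of N-aryloxyacetyl oxazolidinones with alkoxybenzaldehydes. No ring of the target is closed; the only ring is the transient six-membered boron chelate of the transition state and aldolate, which the oxidative work-up destroys. C8'' is controlled by the (R)-benzyl auxiliary, whose benzyl group shields one enolate face in the dipole-opposed conformation (dibutylboron cannot chelate the ring carbonyl), and C7'' is relayed from the (Z)-enolate geometry because the aldehyde aryl group sits equatorial in the chair. This gives the 7'',8''-syn (threo) pair, (2R,3S) in the imide and (7''S,8''S) once C9'' is a methyl group. The step needs syn over anti and one enolate face over the other: the first is secured by the (Z)-geometry that glycolate boron enolates adopt, the second by the auxiliary, while C8 and C8' are too remote to interfere. The same event joins the aryloxy half to the aldehyde half, so two of the four stereocentres and the full carbon–oxygen skeleton arise in one operation, and any enantiomeric impurity carried by 17 becomes a diastereomer that can be removed here.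

Step 10
Reactants: 21 (R)-4-benzyl-3-[(2R,3S)-3-[4-(benzyloxy)-3-methoxyphenyl]-2-{4-[(2R,3S)-4-(4-(benzyloxy)-3-methoxyphenyl)-2,3-dimethylbutyl]-2,6-dimethoxyphenoxy}-3-hydroxypropanoyl]oxazolidin-2-one
Product: 22 (1S,2S)-1-[4-(benzyloxy)-3-methoxyphenyl]-2-{4-[(2R,3S)-4-(4-(benzyloxy)-3-methoxyphenyl)-2,3-dimethylbutyl]-2,6-dimethoxyphenoxy}propane-1,3-diol
Conditions: LiBH4, THF, MeOH (1 equiv), 0 °C
Reagents that add atoms: none
Why: Reductive cleavage of the N-acyl oxazolidinone at the exocyclic carbonyl gives the primary alcohol and returns the auxiliary, and the cold, near-neutral conditions should avoid retro-aldol cleavage and epimerisation at C8''.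

Step 11
Reactants: 22 (1S,2S)-1-[4-(benzyloxy)-3-methoxyphenyl]-2-{4-[(2R,3S)-4-(4-(benzyloxy)-3-methoxyphenyl)-2,3-dimethylbutyl]-2,6-dimethoxyphenoxy}propane-1,3-diol
Product: 23 (2S,3S)-3-[4-(benzyloxy)-3-methoxyphenyl]-2-{4-[(2R,3S)-4-(4-(benzyloxy)-3-methoxyphenyl)-2,3-dimethylbutyl]-2,6-dimethoxyphenoxy}-3-hydroxypropyl 4-methylbenzenesulfonate
Conditions: TsCl, pyridine, CH2Cl2, 0 °C
Reagents that add atoms: p-toluenesulfonyl chloride, Cc1ccc(cc1)S(Cl)(=O)=O
Why: Selective sulfonylation of the primary over the hindered secondary benzylic hydroxyl group on steric grounds.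

Step 12
Reactants: 23 (2S,3S)-3-[4-(benzyloxy)-3-methoxyphenyl]-2-{4-[(2R,3S)-4-(4-(benzyloxy)-3-methoxyphenyl)-2,3-dimethylbutyl]-2,6-dimethoxyphenoxy}-3-hydroxypropyl 4-methylbenzenesulfonate
Product: 24 (1S,2S)-1-[4-(benzyloxy)-3-methoxyphenyl]-2-{4-[(2R,3S)-4-(4-(benzyloxy)-3-methoxyphenyl)-2,3-dimethylbutyl]-2,6-dimethoxyphenoxy}propan-1-ol
Conditions: LiEt3BH, THF, 0 °C → rt
Reagents that add atoms: none
Why: SN2 displacement of the primary tosylate by hydride turns C9'' into the methyl group, because hydride delivery to a primary sulfonate should be faster than oxetane formation or fragmentation from the neighbouring alkoxide, and C7'' and C8'' are not touched.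

Step 13
Reactants: 24 (1S,2S)-1-[4-(benzyloxy)-3-methoxyphenyl]-2-{4-[(2R,3S)-4-(4-(benzyloxy)-3-methoxyphenyl)-2,3-dimethylbutyl]-2,6-dimethoxyphenoxy}propan-1-ol
Product: 25 (7''S,8S,8'R,8''S)-4,4''-dihydroxy-3,3',3'',5'-tetramethoxy-4',8''-oxy-8,8'-sesquineolignan-7''-ol
Conditions: H2 (1 atm), 10% Pd/C, EtOAc/MeOH, rt
Reagents that add atoms: none
Why: Hydrogenolysis of the two aryl benzyl ethers under neutral conditions at atmospheric pressure, where O-benzyl cleavage should be much faster than hydrogenolysis of the secondary benzylic C7''–OH bond, so the reaction is stopped after uptake of two equivalents.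

**Compound list**

1 | meso-2,3-dimethylsuccinic acid, (2R,3S) | OC(=O)[C@H](C)[C@H](C)C(=O)O | starting material
2 | cis-2,3-dimethylsuccinic anhydride, (3R,4S)-3,4-dimethyloxolane-2,5-dione | O=C1[C@H](C)[C@H](C)C(=O)O1 | intermediate
3 | 1-(benzyloxy)-4-bromo-2-methoxybenzene | COc1cc(Br)ccc1OCc1ccccc1 | starting material
4 | [4-(benzyloxy)-3-methoxyphenyl]lithium | COc1cc([Li])ccc1OCc1ccccc1 | intermediate
5 | [4-(benzyloxy)-3-methoxyphenyl]zinc triflate | COc1cc([Zn]OS(=O)(=O)C(F)(F)F)ccc1OCc1ccccc1 | intermediate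
6 | (2S,3R)-4-[4-(benzyloxy)-3-methoxyphenyl]-2,3-dimethyl-4-oxobutanoic acid | COc1cc(C(=O)[C@H](C)[C@H](C)C(=O)O)ccc1OCc1ccccc1 | intermediate
7 | (2S,3S)-4-[4-(benzyloxy)-3-methoxyphenyl]-2,3-dimethylbutanoic acid | COc1cc(C[C@H](C)[C@H](C)C(=O)O)ccc1OCc1ccccc1 | intermediate
8 | (2S,3S)-4-[4-(benzyloxy)-3-methoxyphenyl]-2,3-dimethylbutan-1-ol | COc1cc(C[C@H](C)[C@H](C)CO)ccc1OCc1ccccc1 | intermediate
9 | 1-(benzyloxy)-4-[(2S,3S)-4-iodo-2,3-dimethylbutyl]-2-methoxybenzene | COc1cc(C[C@H](C)[C@H](C)CI)ccc1OCc1ccccc1 | intermediate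
10 | (R)-4-benzyloxazolidin-2-one | O=C1N[C@H](Cc2ccccc2)CO1 | starting material
11 | bromoacetyl bromide | BrCC(Br)=O | starting material
12 | lithium (R)-4-benzyl-2-oxooxazolidin-3-ide | [Li]N1[C@H](Cc2ccccc2)COC1=O | intermediate
13 | (R)-4-benzyl-3-(2-bromoacetyl)oxazolidin-2-one | O=C(CBr)N1[C@H](Cc2ccccc2)COC1=O | intermediate
14 | 4-bromo-2,6-dimethoxyphenol | COc1cc(Br)cc(OC)c1O | starting material
15 | (R)-4-benzyl-3-[2-(4-bromo-2,6-dimethoxyphenoxy)acetyl]oxazolidin-2-one | COc1cc(Br)cc(OC)c1OCC(=O)N1[C@H](Cc2ccccc2)COC1=O | intermediate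
16 | {(2S,3S)-4-[4-(benzyloxy)-3-methoxyphenyl]-2,3-dimethylbutyl}zinc iodide | COc1cc(C[C@H](C)[C@H](C)C[Zn]I)ccc1OCc1ccccc1 | intermediate
17 | (R)-4-benzyl-3-(2-{4-[(2R,3S)-4-(4-(benzyloxy)-3-methoxyphenyl)-2,3-dimethylbutyl]-2,6-dimethoxyphenoxy}acetyl)oxazolidin-2-one | COc1cc(C[C@H](C)[C@H](C)Cc2cc(OC)c(OCC(=O)N3[C@H](Cc4ccccc4)COC3=O)c(OC)c2)ccc1OCc1ccccc1 | intermediate
18 | 4-(benzyloxy)-3-methoxybenzaldehyde (O-benzylvanillin) | O=Cc1ccc(OCc2ccccc2)c(OC)c1 | starting material
19 | (Z)-dibutylboron enolate of 17 | COc1cc(C[C@H](C)[C@H](C)Cc2cc(OC)c(O/C=C(\OB(CCCC)CCCC)N3[C@H](Cc4ccccc4)COC3=O)c(OC)c2)ccc1OCc1ccccc1 | intermediate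
20 | O-dibutylboryl aldolate of 21 | COc1cc(C[C@H](C)[C@H](C)Cc2cc(OC)c(O[C@@H](C(=O)N3[C@H](Cc4ccccc4)COC3=O)[C@@H](OB(CCCC)CCCC)c3ccc(OCc4ccccc4)c(OC)c3)c(OC)c2)ccc1OCc1ccccc1 | intermediate
21 | (R)-4-benzyl-3-[(2R,3S)-3-[4-(benzyloxy)-3-methoxyphenyl]-2-{4-[(2R,3S)-4-(4-(benzyloxy)-3-methoxyphenyl)-2,3-dimethylbutyl]-2,6-dimethoxyphenoxy}-3-hydroxypropanoyl]oxazolidin-2-one | COc1cc(C[C@H](C)[C@H](C)Cc2cc(OC)c(O[C@@H](C(=O)N3[C@H](Cc4ccccc4)COC3=O)[C@@H](O)c3ccc(OCc4ccccc4)c(OC)c3)c(OC)c2)ccc1OCc1ccccc1 | intermediate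
22 | (1S,2S)-1-[4-(benzyloxy)-3-methoxyphenyl]-2-{4-[(2R,3S)-4-(4-(benzyloxy)-3-methoxyphenyl)-2,3-dimethylbutyl]-2,6-dimethoxyphenoxy}propane-1,3-diol | COc1cc(C[C@H](C)[C@H](C)Cc2cc(OC)c(O[C@@H](CO)[C@@H](O)c3ccc(OCc4ccccc4)c(OC)c3)c(OC)c2)ccc1OCc1ccccc1 | intermediate
23 | (2S,3S)-3-[4-(benzyloxy)-3-methoxyphenyl]-2-{4-[(2R,3S)-4-(4-(benzyloxy)-3-methoxyphenyl)-2,3-dimethylbutyl]-2,6-dimethoxyphenoxy}-3-hydroxypropyl 4-methylbenzenesulfonate | COc1cc(C[C@H](C)[C@H](C)Cc2cc(OC)c(O[C@@H](COS(=O)(=O)c3ccc(C)cc3)[C@@H](O)c3ccc(OCc4ccccc4)c(OC)c3)c(OC)c2)ccc1OCc1ccccc1 | intermediate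
24 | (1S,2S)-1-[4-(benzyloxy)-3-methoxyphenyl]-2-{4-[(2R,3S)-4-(4-(benzyloxy)-3-methoxyphenyl)-2,3-dimethylbutyl]-2,6-dimethoxyphenoxy}propan-1-ol | COc1cc(C[C@H](C)[C@H](C)Cc2cc(OC)c(O[C@@H](C)[C@@H](O)c3ccc(OCc4ccccc4)c(OC)c3)c(OC)c2)ccc1OCc1ccccc1 | intermediate
25 | (7''S,8S,8'R,8''S)-4,4''-dihydroxy-3,3',3'',5'-tetramethoxy-4',8''-oxy-8,8'-sesquineolignan-7''-ol | COc1cc(C[C@H](C)[C@H](C)Cc2cc(OC)c(O[C@@H](C)[C@@H](O)c3ccc(O)c(OC)c3)c(OC)c2)ccc1O | target

**Step count**

Total: 13 steps. Longest linear sequence: 11 steps (steps 1–5 and 8–13); steps 6 and 7 form the side branch that joins at step 8.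

**The three steps most likely to fail**

Step 3. The benzylic cation may lose a proton from C8 to a styrene and be reprotonated before hydride arrives, which would erode the configuration at C8; prolonged acid may also cleave the benzyl ether. The fallback removes the carbonyl on a metal surface instead of through a free cation. It sets out from 6 and comes back at 8. Hydrogenolysis of 6 (H2, Pd/C, AcOH, 50 °C) should reduce the aryl ketone to CH2 and remove the benzyl group, giving (2S,3S)-4-(4-hydroxy-3-methoxyphenyl)-2,3-dimethylbutanoic acid F1. Double benzylation (BnBr, K2CO3, DMF) gives benzyl (2S,3S)-4-[4-(benzyloxy)-3-methoxyphenyl]-2,3-dimethylbutanoate F2, and LiAlH4 (THF, 0 °C) reduces the ester to 8.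

Step 8. The alkylzinc may be lost by protonolysis or homocoupling, oxidative addition into the electron-rich aryl bromide may be slow, or the organometallic may attack the imide. The fallback reverses the polarity of the coupling and installs the imide afterwards. It sets out from 9 and comes back at 17. Phenol 14 is protected (MOMCl, i-Pr2NEt, CH2Cl2) as 5-bromo-1,3-dimethoxy-2-(methoxymethoxy)benzene F3 and converted (Mg, THF) into [3,5-dimethoxy-4-(methoxymethoxy)phenyl]magnesium bromide F4. Iron-catalysed Kumada coupling of F4 with iodide 9 (Fe(acac)3, TMEDA, THF, 0 °C) should give 1-(benzyloxy)-4-{(2S,3R)-4-[3,5-dimethoxy-4-(methoxymethoxy)phenyl]-2,3-dimethylbutyl}-2-methoxybenzene F5. Acetal cleavage (HCl, MeOH) frees 4-{(2R,3S)-4-[4-(benzyloxy)-3-methoxyphenyl]-2,3-dimethylbutyl}-2,6-dimethoxyphenol F6, which is alkylated with 13 (K2CO3, acetone) to 17.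

Step 9. Enolisation of the hindered aryloxyacetyl imide may be incomplete, syn selectivity may erode, or the electron-rich benzylic aldolate may undergo retro-aldol cleavage during work-up. The fallback gives up the enolate and makes the C7''–aryl bond instead, with C8'' taken from the chiral pool. It sets out from 9 and comes back at 24. Iodide 9 is taken to the phenol F6 as described for step 8. Mitsunobu reaction of F6 with methyl (R)-lactate (PPh3, DIAD, THF) inverts the lactate centre and should give methyl (S)-2-{4-[(2R,3S)-4-(4-(benzyloxy)-3-methoxyphenyl)-2,3-dimethylbutyl]-2,6-dimethoxyphenoxy}propanoate F7. DIBAL-H (CH2Cl2, −78 °C) gives (S)-2-{4-[(2R,3S)-4-(4-(benzyloxy)-3-methoxyphenyl)-2,3-dimethylbutyl]-2,6-dimethoxyphenoxy}propanal F8. Chelation-controlled (Cram-chelate) addition of [4-(benzyloxy)-3-methoxyphenyl]magnesium bromide F9 (from 3 and Mg; MgBr2·OEt2, CH2Cl2/Et2O, −78 °C) should favour the threo alcohol 24.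

**Further compounds**

F1 | step 3 | (2S,3S)-4-(4-hydroxy-3-methoxyphenyl)-2,3-dimethylbutanoic acid | COc1cc(C[C@H](C)[C@H](C)C(=O)O)ccc1O
F2 | step 3 | benzyl (2S,3S)-4-[4-(benzyloxy)-3-methoxyphenyl]-2,3-dimethylbutanoate | COc1cc(C[C@H](C)[C@H](C)C(=O)OCc2ccccc2)ccc1OCc1ccccc1
F3 | step 8 | 5-bromo-1,3-dimethoxy-2-(methoxymethoxy)benzene | COCOc1c(OC)cc(Br)cc1OC
F4 | step 8 | [3,5-dimethoxy-4-(methoxymethoxy)phenyl]magnesium bromide | COCOc1c(OC)cc([Mg]Br)cc1OC
F5 | step 8 | 1-(benzyloxy)-4-{(2S,3R)-4-[3,5-dimethoxy-4-(methoxymethoxy)phenyl]-2,3-dimethylbutyl}-2-methoxybenzene | COc1cc(C[C@H](C)[C@H](C)Cc2cc(OC)c(OCOC)c(OC)c2)ccc1OCc1ccccc1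
F6 | step 8 | 4-{(2R,3S)-4-[4-(benzyloxy)-3-methoxyphenyl]-2,3-dimethylbutyl}-2,6-dimethoxyphenol | COc1cc(C[C@H](C)[C@H](C)Cc2cc(OC)c(O)c(OC)c2)ccc1OCc1ccccc1
F7 | step 9 | methyl (S)-2-{4-[(2R,3S)-4-(4-(benzyloxy)-3-methoxyphenyl)-2,3-dimethylbutyl]-2,6-dimethoxyphenoxy}propanoate | COc1cc(C[C@H](C)[C@H](C)Cc2cc(OC)c(O[C@@H](C)C(=O)OC)c(OC)c2)ccc1OCc1ccccc1
F8 | step 9 | (S)-2-{4-[(2R,3S)-4-(4-(benzyloxy)-3-methoxyphenyl)-2,3-dimethylbutyl]-2,6-dimethoxyphenoxy}propanal | COc1cc(C[C@H](C)[C@H](C)Cc2cc(OC)c(O[C@@H](C)C=O)c(OC)c2)ccc1OCc1ccccc1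
F9 | step 9 | [4-(benzyloxy)-3-methoxyphenyl]magnesium bromide | COc1cc([Mg]Br)ccc1OCc1ccccc1
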